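| flask | substrate | partner | second reagent | remark | time |
|---|---|---|---|---|---|
| dawn | 20 mM | 60 mM | 2 mM (fed, over 10 h) | run made earlier; the fed solution adds 0.50 times the starting volume |  |
| spring | 20 mM | 60 mM | 45 mM (fed, over 10 h) | run made earlier; the fed solution adds 0.50 times the starting volume |  |
| elm | 20 mM | 60.0 mM | 4.00 mM (fed, over 10 h) | the fed solution adds 0.50 times the starting volume | 3.0 d |
| maple | 20 mM | 60.0 mM | 8.00 mM (fed, over 10 h) | the fed solution adds 0.50 times the starting volume | 3.0 d |
| cedar | 20 mM | 60.0 mM | 15.0 mM (fed, over 10 h) | the fed solution adds 0.50 times the starting volume | 3.0 d |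
| birch | 20 mM | 60.0 mM | 30.0 mM (fed, over 10 h) | the fed solution adds 0.50 times the starting volume | 3.0 d |
| ash | 20 mM | 60.0 mM | 60.0 mM (fed, over 10 h) | the fed solution adds 0.50 times the starting volume | 3.0 d |

| run | time / d | target / % |
|---|---|---|
| dawn | 0.250 | 0 |
| dawn | 0.333 | 1 |
| dawn | 0.500 | 2 |
| dawn | 0.833 | 4 |
| dawn | 1.25 | 4 |
| dawn | 2.08 | 10 |
| dawn | 3.00 | 11 |
| spring | 0.167 | 6 |
| spring | 0.500 | 19 |
| spring | 0.833 | 22 |
| spring | 1.25 | 20 |
| spring | 1.67 | 22 |
| spring | 2.50 | 15 |
| spring | 3.00 | 16 |

(readings scatter by 2 percentage points)

- amounts are per litre of the starting volume; all of the dose is in the solution fed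
- "hardly changes" means that all values lie within two and a half points (for a concentration: within two and a half percent of the largest)

* amount of target at the end, in percent of the substrate charged for elm, maple, cedar, birch, ash, in this order
* the shape of the row from first to last (rises all the way / hardly changes / rises, then falls / falls all the way / falls, then rises)

1. At early times, the spring run reads 6% at 0.167 d and the dawn run reads 0% at 0.250 d. Both runs are still being fed, since the feed lasts 0.417 d.

2. The next rung is the spring run's top. It reads 22% at 0.833 d and 22% at 1.67 d. With a scatter of 2 percentage points, I read this as a plateau.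

3. Then the spring run sinks to 16% at 3.00 d. Something consumes target, and I take it to be a second use of second reagent, on the target itself.

4. The last rung is the dawn run's climb. It reads 10% at 2.08 d and 11% at 3.00 d.

5. For elm, 20.0% is the dose ratio: the whole charge of second reagent as a percentage of the substrate charge. The dawn run has a dose ratio of 10.0%, so its last reading suggests about one target per second reagent used.

6. My rule follows from that. Below 100%, second reagent is the limiting reagent, and target can't pass the dose ratio. Elm is capped at 20.0%, maple at 40.0% and cedar at 75.0%. Above 100%, second reagent exceeds the substrate charged, and the spring run, at 225%, shows target being lost. So I expect the row to turn near a dose ratio of 100%, between cedar and birch, whose dose ratio is 150%. My reckoning gives caps and a turning region, not point values.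

7. The forecast gives 13%, 18%, 21%, 19% and 11%, with the shape rises, then falls. It reads a selectivity from the spring run and says “That ratio caps the yield near 22%”.

8. The equations are:

    substrate + partner → intermediate (k = 1.74 M⁻¹ h⁻¹)
    second reagent + intermediate → target (k = 3.40 M⁻¹ h⁻¹)
    second reagent + target → over-reaction product (k = 3.54 M⁻¹ h⁻¹)

The flask gives 14.8%, 23.9%, 31.1%, 26.9% and 7.41%, with the shape rises, then falls. The row turns at 19 mM, a dose ratio of 92.7%. Elm's target ends at 74.0% of its dose ratio. In both reagent steps the second reagent's concentration cancels from the ratio of rates, leaving intermediate against target. In elm at 3.00 d, second reagent goes to intermediate 5.3 times as fast as to target, with 81.3% intermediate beside 14.8% target. Ash, at a dose ratio of 300%, holds 4.36% intermediate, 7.41% target and 86.1% over-reaction product at 3.00 d.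

(The earlier runs and the new flask were computed with made-up constants, noise included.)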